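## The problem

- **Ring system.** The target is a 2-arylchroman. Ring A is a phloroglucinol-type benzene carrying 5-OH, 7-OMe and a prenyl group on C8. It is fused through C4a–C8a to the dihydropyran ring C, which carries the 4-hydroxyphenyl ring B on C2 and a hydroxyl on C4.
- **Stereocentres.** C2 (S) and C4 (R) stand 1,3 across C3, with the C2 aryl group and the C4 hydroxyl trans on ring C.
- **Control.** C2 can direct C4 but not the reverse. Hydride adds to a C4 ketone axially, on the face of the axial H2, and gives the 2,4-cis alcohol. C2 therefore has to come from a reagent-controlled step, and C4 from substrate-controlled reduction followed by a stereospecific inversion.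
- **Fragile C4.** The C4 hydroxyl is benzylic to a ring that donates through O1 and O5 (ortho) and O7 (para). Acid, a Lewis acid, or a leaving group on O4 beside a free 5-phenoxide leads to the C4 cation or the ortho-quinone methide, and from there to epimerisation, solvolysis, elimination to the flav-3-ene or attack of C6 of a second molecule.
- **Other limits.** The prenyl olefin excludes hydrogenation, hydroboration, strong acid and electrophilic oxidants. At the flavanone level C2 is lost by retro-oxa-Michael opening whenever an enolate or a strong base is present. The prenyl group must end on C8 and not on the equally activated C6.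
- **Enabling feature.** With C4 at the ketone oxidation level, the C3–C4 bond of ring C is the double bond of an enol ether. Ring C is then a 4-silyloxy-2H-chromene, closable by olefin metathesis between a 1-silyloxyvinyl group on C4a (an enolised acetyl group) and a vinyl group on the carbon that becomes C2. O5 lies para to C8, so the prenyl group can ride on O5 through that step and be moved to C8 afterwards by a Claisen–Cope sequence.

## Retrosynthesis

**20 ⇒ 19 ⇒ 18 (unmasking).** The last bond cut is O5–Si (20 from 19, fluoride); before it the acyl–oxygen bonds at O4 and O4' are cut (19 from 18). The order is dictated by the ortho-quinone methide problem: a 5-phenoxide must never coexist with an ester on O4, so the C4 ester is removed first, by hydride at the acyl carbon, and only then is O5 set free. Basic methanolysis of all groups at once would be shorter but would deliver the 4-methyl ether or the flav-3-ene. The forward reactions must leave the C4–O bond untouched.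

**18 ⇒ 17 ⇒ 16 (C4).** The C4–O bond of 18 is traced to the epimeric alcohol 17 by Mitsunobu inversion, and the C4–H bond of 17 to ketone 16 by hydride addition. Direct reduction to the trans alcohol is not available, because both small and bulky hydrides prefer the axial trajectory in a chroman-4-one and the peri substituent on C5 blocks the equatorial one further. O5 is silylated in 16, not acylated: an acyl group would migrate to the C4 alkoxide through a six-membered transition state, and a free phenol would expel the activated O4.

**16 ⇒ 15 ⇒ 12 (prenyl).** After removal of the silyl group (15), the C8–CH2 bond is traced to the O5–CH2 bond of the 5-O-prenyl flavanone 12 through the para-dienone 14 and the ortho-dienone 13. Direct C-prenylation of a 5-hydroxy-7-methoxyflavanone would give C6/C8/O mixtures and needs base that opens the flavanone. The europium-catalysed Claisen–Cope shift of 5-O-prenylflavanones is known to end on C8 and liberates the 5-OH in the same event. The forward reaction must run [3,3] to C6 and a second [3,3] to C8 before the dienone tautomerises.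

**12 ⇒ 11 ⇒ 10 (ring C, key disconnection).** Ketone 12 is the hydrolysis product of silyl enol ether 11, and 11 is opened across C3=C4 to the diene 10. The neighbouring cuts each have a drawback:

- O1–C2 (oxa-Michael of a chalcone) sets C2 under equilibrating conditions.
- C4–C4a (acylation) needs a Lewis acid beside a benzylic ether and a prenyl group.

Metathesis is neutral, makes no stereocentre and leaves C2 alone. Precursor 10 is acyclic in ring C and carries its only stereocentre on an ether carbon. The forward reaction must close onto a hindered 1,1-disubstituted enol ether in preference to any reaction of the prenyl olefin, which is why the prenyl sits on O5. From C8 it would close a seven-membered ring with the vinyl group.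

**10 ⇒ 9 ⇒ 3 + 8 (C2).** The O–Si bond of 10 leads to methyl ketone 9, and the O1–C2 bond of 9 is cut to phenol 3 and the linear cinnamyl carbonate 8. Iridium-catalysed allylic etherification forms this bond at the branched position and sets C2 from an achiral, linear electrophile. A Mitsunobu coupling of a preformed allylic alcohol would risk allylic transposition and is kept as fallback. Ring B carries a pivalate instead of a silyl ether: the weaker donor disfavours ionisation of the iridium allyl, of the product ether and of every later C2–O1 bond, and it is removed in the same hydride step as the C4 ester.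

**8 ⇒ 7 ⇒ 5 ⇒ 4 (ring B fragment).** The carbonate C–O bond of 8 leads to alcohol 7. The C1 oxidation level of 7 is traced through the mixed anhydride 6 to acid 5, and the pivalate of 5 to 4-hydroxycinnamic acid 4. Protecting first and reducing through the mixed anhydride avoids a hydride reagent that would strip the aryl ester.

**3 ⇒ 1 + 2 (ring A fragment).** The O–CH2 bond of 3 is cut to the symmetrical 2',6'-dihydroxy-4'-methoxyacetophenone 1 and prenyl bromide 2. The two hydroxyls of 1 are equivalent, and after the first alkylation the second is locked in a hydrogen bond to the acetyl group, so mono-alkylation is all that is asked.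

## Roads not taken

**Alternative 1:** ortho-quinone methide plus styrene hetero-Diels–Alder.

- **Cut:** O1–C2 and C3–C4 together.
- **Forward step:** the salicylaldehyde A2 and an orthoformate give, under a chiral confined imidodiphosphorimidate acid, the 4-methoxy ortho-quinone methide A4, which adds 4-vinylphenyl acetate A3 to give the 4-methoxyflavan A1.
- **Merits:** two ring bonds and C2 are made in one convergent, catalyst-controlled step. The prenyl group is on C8 from the start, so no prenyl migration is needed. The sequence would be several steps shorter if A2 is easily made.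
- **Weak points:**
  - The catalyst is a very strong acid and the substrate carries a trisubstituted olefin that can be protonated or act as a competing 2π partner.
  - A3 is only a moderately electron-rich dienophile, and A2 is a hindered, fully substituted aldehyde.
  - A1 carries C4 as a methyl ether of undefined configuration. Turning it into the (4R)-alcohol means ionising C4 in water, the very process that epimerises and destroys the target.
  - A2 needs its own regiodefined prenylation and selective silylation.
- **Comparison:** on step economy and convergence this road is better. The chosen plan sets against it that each stereocentre comes from a reaction with a known stereochemical course (allylic etherification, axial hydride addition, SN2 inversion), and that neither the prenyl group nor C4 meets a strong acid.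

**Alternative 2:** three-component carbonylative annulation to the flavone.

- **Cut:** C4a–C4, C4–C3 and O1–C2.
- **Forward step:** the iodophenol A6, CO and the arylacetylene A7 combine under PdCl2(PPh3)2 in Et2NH to the flavone A5.
- **Merits:** robust palladium chemistry from three simple pieces, the prenyl group already on C8, and a flat, easily purified product. The ring construction is more dependable than a metathesis onto an enol ether.
- **Weak points:**
  - A5 has no stereocentre, so C2 must then be made by enantioselective 1,4-reduction of a hindered 5-alkoxyflavone without touching the prenyl olefin, and hydrogenation is excluded.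
  - The C4 problem follows unchanged.
  - The 5-methyl ether must be cleaved selectively with a boron halide in the presence of the prenyl group.
  - Five-membered closure and amine addition to the alkynone intermediate compete in the annulation.
- **Comparison:** the ring is made more reliably, but both stereocentres are left open afterwards. The chosen plan fixes C2 before the ring closes and obtains the free 5-OH from the prenyl shift itself; the step count would be no lower.

**Alternative 3:** chiral aryl ether acid closed by Friedel–Crafts acylation.

- **Cut:** C4–C4a.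
- **Forward step:** the acid A9 is converted to the acyl chloride A10, which cyclises with SnCl4 at low temperature onto the only reachable position, C4a, to give the flavanone A8.
- **Merits:** a classical, regiochemically unambiguous closure that arrives at the C8-prenylated flavanone directly, saving the prenyl migration and the enol ether steps.
- **Weak points:**
  - A β-aryloxy acyl chloride under a Lewis acid can lose the phenol by β-elimination or ionise at the benzylic C2–O bond; either erodes C2.
  - SnCl4 and the HCl it releases threaten the prenyl olefin.
  - The 5-methyl ether again needs selective cleavage.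
  - Enantiopure A9 requires its own asymmetric C–O bond formation onto an ortho-prenylated phenol.
- **Comparison:** it is shorter after ring closure. The chosen plan sets against it a ring closure in a neutral medium that cannot touch C2 or the prenyl group, and a 5-oxygen that never has to be demethylated.

Key step: step 7

Assumption: prenyl means 3-methylbut-2-en-1-yl, and flavan numbering is used (O1, C2–C4, C4a, C5–C8, C8a; primed locants for ring B).

Assumption: step 5 uses the phosphoramidite antipode that gives the (S)-ether. By the usual facial course of this catalyst family this is expected to be the (Sa,Sc,Sc) ligand, but this is unverified and would be confirmed on the first batch.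

## Route

Step 1
Reactants: 1 2',6'-dihydroxy-4'-methoxyacetophenone; 2 prenyl bromide (1-bromo-3-methylbut-2-ene)
Product: 3 2'-hydroxy-4'-methoxy-6'-(3-methylbut-2-enyloxy)acetophenone
Conditions: K2CO3 (1.1 equiv), 2 (1.05 equiv), acetone, reflux
Reagents that add atoms: none
Why: Williamson O-alkylation of one of two equivalent phenols; after the first alkylation the remaining hydroxyl is tied up in a hydrogen bond to the acetyl group and is much less nucleophilic, so the mono-ether should predominate.

Step 2
Reactants: 4 (E)-4-hydroxycinnamic acid
Product: 5 (E)-4-(pivaloyloxy)cinnamic acid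
Conditions: PivCl (1.05 equiv), aq. NaOH (2.1 equiv), THF/H2O, 0 °C; then aq. HCl to pH 3
Reagents that add atoms: pivaloyl chloride, CC(C)(C)C(=O)Cl
Why: Schotten–Baumann acylation; the phenoxide is acylated faster than the carboxylate, and any mixed anhydride formed at the carboxyl group is hydrolysed in the aqueous base.

Step 3
Reactants: 5 (E)-4-(pivaloyloxy)cinnamic acid
Product: 7 (E)-4-(3-hydroxyprop-1-enyl)phenyl pivalate, via mixed carbonic anhydride 6 (not isolated)
Conditions: ClCO2Et, Et3N, THF, −10 °C; filtration; NaBH4, THF/H2O, 0 °C
Reagents that add atoms: none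
Why: Reduction of a carboxylic acid through its mixed carbonic anhydride; NaBH4 attacks the activated acyl carbon at 0 °C and leaves the hindered aryl pivalate and the conjugated olefin alone, as in the known preparation of 4-acyloxycinnamyl alcohols.

Step 4
Reactants: 7 (E)-4-(3-hydroxyprop-1-enyl)phenyl pivalate
Product: 8 (E)-4-[3-(methoxycarbonyloxy)prop-1-enyl]phenyl pivalate
Conditions: ClCO2Me, pyridine, CH2Cl2, 0 °C
Reagents that add atoms: methyl chloroformate, COC(=O)Cl
Why: Acylation of a primary allylic alcohol to the methyl carbonate, the standard leaving group for iridium-catalysed allylic substitution.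

Step 5
Reactants: 3 2'-hydroxy-4'-methoxy-6'-(3-methylbut-2-enyloxy)acetophenone; 8 (E)-4-[3-(methoxycarbonyloxy)prop-1-enyl]phenyl pivalate
Product: 9 (S)-4-[1-(2-acetyl-5-methoxy-3-prenyloxyphenoxy)allyl]phenyl pivalate
Conditions: [Ir(cod)Cl]2 (2 mol%), O,O'-(1,1'-binaphthalene-2,2'-diyl) N,N-bis(1-phenylethyl)phosphoramidite (4 mol%, antipode giving the S ether), preactivation with n-PrNH2; 3 (1.5 equiv), K3PO4 (1.5 equiv), THF, 25–40 °C
Reagents that add atoms: none
Why: Iridium-catalysed asymmetric allylic etherification: the cyclometalated iridium–phosphoramidite complex ionises the carbonate to a π-allyl complex, which the phenoxide attacks at the aryl-substituted terminus anti to the metal, so the branched ether forms and the ligand antipode fixes C2 as S. The excess phenol buffers the methoxide released, which protects the pivalate, and the weakly donating 4-pivaloyloxy group disfavours re-ionisation of the product, the usual cause of lost branched selectivity and enantiomeric purity with electron-rich cinnamyl systems.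

Step 6
Reactants: 9 (S)-4-[1-(2-acetyl-5-methoxy-3-prenyloxyphenoxy)allyl]phenyl pivalate
Product: 10 (S)-4-[1-(2-[1-(tert-butyldimethylsilyloxy)vinyl]-5-methoxy-3-prenyloxyphenoxy)allyl]phenyl pivalate
Conditions: TBSOTf (1.5 equiv), Et3N (3 equiv), CH2Cl2, −20 → 0 °C
Reagents that add atoms: tert-butyldimethylsilyl trifluoromethanesulfonate, CC(C)(C)[Si](C)(C)OS(=O)(=O)C(F)(F)F
Why: Soft enolisation of an aryl methyl ketone (O-silylation, then deprotonation of the only α-position by the amine); no strong base is present, so the benzylic, allylic C–H next to oxygen is not removed and C2 is safe from Wittig-type rearrangement.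

Step 7
Reactants: 10 (S)-4-[1-(2-[1-(tert-butyldimethylsilyloxy)vinyl]-5-methoxy-3-prenyloxyphenoxy)allyl]phenyl pivalate
Product: 11 (2S)-4-(tert-butyldimethylsilyloxy)-7-methoxy-5-prenyloxy-2-[4-(pivaloyloxy)phenyl]-2H-chromene
Conditions: second-generation Grubbs catalyst (H2IMes)(PCy3)Cl2Ru=CHPh (5–10 mol%), toluene (0.005 M), 70 °C, argon purge
Reagents that add atoms: none
Why: Ring-closing olefin metathesis of an olefinic silyl enol ether: the benzylidene exchanges first with the only monosubstituted olefin, the vinyl group on the ether carbon, giving a ruthenium alkylidene held within reach of the enol ether. Intramolecular [2+2] addition to the 1,1-disubstituted silyl enol ether gives a ruthenacyclobutane, whose cycloreversion forms the trisubstituted C3=C4 enol ether and releases the ruthenium methylidene, which carries the chain with loss of ethene. The closest known reactions are the closure of olefinic silyl enol ethers to five- to seven-membered cyclic silyl enol ethers and the closure of ortho-vinylaryl 1-arylallyl ethers to 2-aryl-2H-chromenes with the same catalyst. Ring C closes as a six-membered ring with the new double bond endocyclic, so no olefin geometry question arises. No stereocentre is created; C2, set in step 5, is untouched because the medium is neutral and aprotic and neither the C2–O1 nor the C2–H bond takes part. The step needs chemoselectivity among three olefins: the carbene on the vinyl group reaches the enol ether through a six-membered ring but the O5 prenyl olefin only through a nine-membered one, and direct loading on the trisubstituted prenyl or the 1,1-disubstituted enol ether olefin is much slower than on the vinyl group. High dilution and removal of ethene favour ring closure over dimerisation through the vinyl groups.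

Step 8
Reactants: 11 (2S)-4-(tert-butyldimethylsilyloxy)-7-methoxy-5-prenyloxy-2-[4-(pivaloyloxy)phenyl]-2H-chromene
Product: 12 (2S)-7-methoxy-5-prenyloxy-4'-pivaloyloxyflavanone
Conditions: 1 M aq. HCl/THF (1:10), 0 °C
Reagents that add atoms: none
Why: Acid hydrolysis of a silyl enol ether by protonation at C3 and loss of the silyl group from the oxocarbenium ion; no enolate is formed, so the retro-oxa-Michael opening that would racemise C2 has no entry, and the prenyl ether and pivalate tolerate brief dilute acid.

Step 9
Reactants: 12 (2S)-7-methoxy-5-prenyloxy-4'-pivaloyloxyflavanone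
Product: 15 (2S)-5-hydroxy-7-methoxy-8-prenyl-4'-pivaloyloxyflavanone, via C6 ortho-dienone 13 (not isolated), via C8 para-dienone 14 (not isolated)
Conditions: Eu(fod)3 (10 mol%), CHCl3, 60 °C, sealed vessel
Reagents that add atoms: none
Why: Lanthanide-catalysed aromatic Claisen rearrangement followed by Cope rearrangement: trivalent europium chelated between O5 and the C4 carbonyl triggers the [3,3] shift to C6, the reverse-prenyl dienone undergoes a second [3,3] shift to C8, and tautomerisation gives the chelated 5-hydroxy-8-prenylflavanone, as known for 5-O-prenylflavanones with a 4'-acyloxy group. The weakly donating pivalate keeps the C2–O1 bond from ionising under the Lewis acid.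

Step 10
Reactants: 15 (2S)-5-hydroxy-7-methoxy-8-prenyl-4'-pivaloyloxyflavanone
Product: 16 (2S)-5-(tert-butyldimethylsilyloxy)-7-methoxy-8-prenyl-4'-pivaloyloxyflavanone
Conditions: TBSOTf (1.3 equiv), 2,6-lutidine (2.5 equiv), CH2Cl2, −78 → −20 °C
Reagents that add atoms: tert-butyldimethylsilyl trifluoromethanesulfonate, CC(C)(C)[Si](C)(C)OS(=O)(=O)C(F)(F)F
Why: Silylation of a hydrogen-bonded phenol with the silyl triflate and a hindered base; at low temperature the ketone is not enol-silylated and the base is too weak to open the flavanone. A silyl group is used because an acyl group on O5 would migrate to the C4 alkoxide in the next step.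

Step 11
Reactants: 16 (2S)-5-(tert-butyldimethylsilyloxy)-7-methoxy-8-prenyl-4'-pivaloyloxyflavanone
Product: 17 (2S,4S)-5-(tert-butyldimethylsilyloxy)-7-methoxy-8-prenyl-4'-pivaloyloxyflavan-4-ol (2,4-cis)
Conditions: NaBH4, THF/MeOH (5:1), 0 °C; acetone, then pH 7 phosphate buffer
Reagents that add atoms: none
Why: Substrate-controlled hydride reduction of a flavanone: with the C2 aryl group equatorial, hydride enters axially on the face of the axial H2 and gives the equatorial 4-hydroxyl cis to the aryl group, that is 4S. The peri silyloxy group blocks the equatorial trajectory further, and the low temperature and borate-bound alkoxide keep silyl migration from O5 to O4 slow.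

Step 12
Reactants: 17 (2S,4S)-5-(tert-butyldimethylsilyloxy)-7-methoxy-8-prenyl-4'-pivaloyloxyflavan-4-ol
Product: 18 (2S,4R)-4-(4-nitrobenzoyloxy)-5-(tert-butyldimethylsilyloxy)-7-methoxy-8-prenyl-4'-pivaloyloxyflavan (2,4-trans)
Conditions: 4-nitrobenzoic acid, PPh3, DIAD, toluene/THF, −20 → 0 °C
Reagents that add atoms: 4-nitrobenzoic acid, OC(=O)c1ccc(cc1)[N+](=O)[O-]
Why: Mitsunobu inversion, known for 2,4-cis-flavan-4-ols: the carboxylate displaces the equatorial oxyphosphonium group from the axial direction with inversion and sets C4 as R. Any share of the reaction that runs through the C4 cation should converge on the same ester, because axial capture with the aryl group equatorial is favoured and the axial ester avoids the peri substituent on C5. The silyl group on O5 prevents expulsion of the activated O4 by a phenol.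

Step 13
Reactants: 18 (2S,4R)-4-(4-nitrobenzoyloxy)-5-(tert-butyldimethylsilyloxy)-7-methoxy-8-prenyl-4'-pivaloyloxyflavan
Product: 19 (2S,4R)-5-(tert-butyldimethylsilyloxy)-7-methoxy-8-prenylflavan-4,4'-diol (2,4-trans)
Conditions: i-Bu2AlH (excess), THF/toluene, −78 °C; aq. potassium sodium tartrate
Reagents that add atoms: none
Why: Reductive cleavage of both esters by hydride attack at the acyl carbons; the C4–O bond is not broken, so the configuration is kept, and the resulting aluminium alkoxide on O4 is no leaving group. The C4 ester is removed here, before O5 is unmasked, so that a 5-phenoxide never sits beside an O4 ester.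

Step 14
Reactants: 19 (2S,4R)-5-(tert-butyldimethylsilyloxy)-7-methoxy-8-prenylflavan-4,4'-diol
Product: 20 (2S,4R)-4,5,4'-trihydroxy-7-methoxy-8-prenylflavan
Conditions: Bu4NF, AcOH (1:1), THF, 0 °C; pH 7 buffer
Reagents that add atoms: none
Why: Fluoride cleavage of the aryl silyl ether under buffered conditions; the free C4 hydroxyl is not a leaving group, so the phenoxide formed cannot generate the ortho-quinone methide, and no acid is used at any point of the isolation.

## Compound list

1 | 2',6'-dihydroxy-4'-methoxyacetophenone | CC(=O)c1c(O)cc(OC)cc1O | starting material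
2 | prenyl bromide (1-bromo-3-methylbut-2-ene) | CC(C)=CCBr | starting material
3 | 2'-hydroxy-4'-methoxy-6'-(3-methylbut-2-enyloxy)acetophenone | CC(=O)c1c(O)cc(OC)cc1OCC=C(C)C | intermediate
4 | (E)-4-hydroxycinnamic acid | O=C(O)/C=C/c1ccc(O)cc1 | starting material
5 | (E)-4-(pivaloyloxy)cinnamic acid | O=C(O)/C=C/c1ccc(OC(=O)C(C)(C)C)cc1 | intermediate
6 | ethoxycarbonyl (E)-3-[4-(pivaloyloxy)phenyl]prop-2-enoate (mixed carbonic anhydride) | CCOC(=O)OC(=O)/C=C/c1ccc(OC(=O)C(C)(C)C)cc1 | intermediate
7 | (E)-4-(3-hydroxyprop-1-enyl)phenyl pivalate | OC/C=C/c1ccc(OC(=O)C(C)(C)C)cc1 | intermediate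
8 | (E)-4-[3-(methoxycarbonyloxy)prop-1-enyl]phenyl pivalate | COC(=O)OC/C=C/c1ccc(OC(=O)C(C)(C)C)cc1 | intermediate
9 | (S)-4-[1-(2-acetyl-5-methoxy-3-prenyloxyphenoxy)allyl]phenyl pivalate | CC(=O)c1c(OCC=C(C)C)cc(OC)cc1O[C@H](c1ccc(OC(=O)C(C)(C)C)cc1)C=C | intermediate
10 | (S)-4-[1-(2-[1-(tert-butyldimethylsilyloxy)vinyl]-5-methoxy-3-prenyloxyphenoxy)allyl]phenyl pivalate | C=C(O[Si](C)(C)C(C)(C)C)c1c(OCC=C(C)C)cc(OC)cc1O[C@H](c1ccc(OC(=O)C(C)(C)C)cc1)C=C | intermediate
11 | (2S)-4-(tert-butyldimethylsilyloxy)-7-methoxy-5-prenyloxy-2-[4-(pivaloyloxy)phenyl]-2H-chromene | COc1cc(OCC=C(C)C)c2c(c1)O[C@H](c1ccc(OC(=O)C(C)(C)C)cc1)C=C2O[Si](C)(C)C(C)(C)C | intermediate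
12 | (2S)-7-methoxy-5-prenyloxy-4'-pivaloyloxyflavanone | COc1cc(OCC=C(C)C)c2c(c1)O[C@H](c1ccc(OC(=O)C(C)(C)C)cc1)CC2=O | intermediate
13 | (2S)-7-methoxy-6-(2-methylbut-3-en-2-yl)-2-[4-(pivaloyloxy)phenyl]-2,3-dihydro-6H-chromene-4,5-dione (ortho-dienone, C6 epimers) | COC1C(C(C)(C)C=C)C(=O)C2=C(C=1)O[C@H](c1ccc(OC(=O)C(C)(C)C)cc1)CC2=O | intermediate
14 | (2S)-7-methoxy-8-(3-methylbut-2-enyl)-2-[4-(pivaloyloxy)phenyl]-2,3-dihydro-8H-chromene-4,5-dione (para-dienone, C8 epimers) | COC1=CC(=O)C2=C(C1CC=C(C)C)O[C@H](c1ccc(OC(=O)C(C)(C)C)cc1)CC2=O | intermediate
15 | (2S)-5-hydroxy-7-methoxy-8-prenyl-4'-pivaloyloxyflavanone | COc1cc(O)c2c(c1CC=C(C)C)O[C@H](c1ccc(OC(=O)C(C)(C)C)cc1)CC2=O | intermediate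
16 | (2S)-5-(tert-butyldimethylsilyloxy)-7-methoxy-8-prenyl-4'-pivaloyloxyflavanone | COc1cc(O[Si](C)(C)C(C)(C)C)c2c(c1CC=C(C)C)O[C@H](c1ccc(OC(=O)C(C)(C)C)cc1)CC2=O | intermediate
17 | (2S,4S)-5-(tert-butyldimethylsilyloxy)-7-methoxy-8-prenyl-4'-pivaloyloxyflavan-4-ol | COc1cc(O[Si](C)(C)C(C)(C)C)c2c(c1CC=C(C)C)O[C@H](c1ccc(OC(=O)C(C)(C)C)cc1)C[C@@H]2O | intermediate
18 | (2S,4R)-4-(4-nitrobenzoyloxy)-5-(tert-butyldimethylsilyloxy)-7-methoxy-8-prenyl-4'-pivaloyloxyflavan | COc1cc(O[Si](C)(C)C(C)(C)C)c2c(c1CC=C(C)C)O[C@H](c1ccc(OC(=O)C(C)(C)C)cc1)C[C@H]2OC(=O)c1ccc(cc1)[N+](=O)[O-] | intermediate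
19 | (2S,4R)-5-(tert-butyldimethylsilyloxy)-7-methoxy-8-prenylflavan-4,4'-diol | COc1cc(O[Si](C)(C)C(C)(C)C)c2c(c1CC=C(C)C)O[C@H](c1ccc(O)cc1)C[C@H]2O | intermediate
20 | (2S,4R)-4,5,4'-trihydroxy-7-methoxy-8-prenylflavan | COc1cc(O)c2c(c1CC=C(C)C)O[C@H](c1ccc(O)cc1)C[C@H]2O | target

## Step count and risks

Total step count: 14. Longest linear sequence: 13 steps (from 4 through steps 2–14); the ring A branch from 1 is 11 steps.

**Step 7 (key step).**
- **What may go wrong:** closure onto the hindered, electron-rich 1,1-disubstituted enol ether may be slow. That would allow dimerisation through the vinyl groups, catalyst loading on the prenyl ether followed by closure onto the enol ether from the O5 side with loss of isobutene, isomerisation of the allyl ether by ruthenium hydride species, or premature hydrolysis of the enol ether.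
- **Fallback:** ring C is closed at O1–C2 instead. Starting from 3, Claisen–Schmidt condensation with 4-hydroxybenzaldehyde (KOH, EtOH) would give (E)-1-[2-hydroxy-4-methoxy-6-(3-methylbut-2-enyloxy)phenyl]-3-(4-hydroxyphenyl)prop-2-en-1-one F1. Acylation of its only non-chelated hydroxyl (PivCl, Et3N) would give the chalcone pivalate (E)-4-[3-(2-hydroxy-4-methoxy-6-prenyloxyphenyl)-3-oxoprop-1-enyl]phenyl pivalate F2. Intramolecular oxa-Michael addition under a quinidine- or quinine-derived bifunctional thiourea catalyst (the pseudoenantiomer that gives 2S) returns to the route at 12. Enantiomeric purity is less secure on this road and would have to be raised by crystallisation.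

**Step 5.**
- **What may go wrong:** the chelated ortho-acyl phenoxide may be too weak a nucleophile. The iridium allyl may then be captured at carbon of the phloroglucinol-type ring, branched selectivity and enantiomeric purity may drift by reversible ionisation of the product, or the pivaloyl group may transfer to phenoxide.
- **Fallback:** the O1–C2 bond is made by SN2 at a preformed stereocentre. Starting from 8, iridium-catalysed allylic hydroxylation with KHCO3 and the antipodal ligand would give (R)-4-(1-hydroxyprop-2-enyl)phenyl pivalate F3. Mitsunobu etherification of F3 with 3 (PPh3, DIAD, toluene, 0 °C) proceeds with inversion and comes back to the route at 9. Allylic transposition and partial racemisation are the hazards of this road.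

**Step 12.**
- **What may go wrong:** the activated C4 oxyphosphonium ion may ionise, giving loss of stereospecificity or elimination to the flav-3-ene. The peri silyloxy group may slow the substitution, and the silyl group may migrate.
- **Fallback:** C4 is set by reagent control without inversion. Starting from 16, Corey–Bakshi–Shibata reduction with catecholborane (toluene, −78 °C; the (S)-oxazaborolidine is expected to give 4R by the aryl-large model) would give (2S,4R)-5-(tert-butyldimethylsilyloxy)-7-methoxy-8-prenyl-4'-pivaloyloxyflavan-4-ol F4. Removal of the pivalate with i-Bu2AlH returns to the route at 19. The catalyst works against the substrate bias here, so the diastereoselectivity is uncertain.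

**Step 13.**
- **What may go wrong:** aluminium may assist ionisation of the C4 ester, followed by hydride capture at C4 (loss of the oxygen) or elimination. The nitro group may be partly reduced.
- **Fallback:** the ester is chosen so that it can be removed without a Lewis acid or an alkoxide. Starting from 17, Mitsunobu inversion with formic acid would give the formate (2S,4R)-4-formyloxy-5-(tert-butyldimethylsilyloxy)-7-methoxy-8-prenyl-4'-pivaloyloxyflavan F5. Aminolysis with methylamine in THF at 0 °C → room temperature removes the formyl and pivaloyl groups, leaves the aryl silyl ether and comes back to the route at 19.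

## Further compounds

F1 | step 7 | (E)-1-[2-hydroxy-4-methoxy-6-(3-methylbut-2-enyloxy)phenyl]-3-(4-hydroxyphenyl)prop-2-en-1-one | COc1cc(O)c(C(=O)/C=C/c2ccc(O)cc2)c(OCC=C(C)C)c1
F2 | step 7 | (E)-4-[3-(2-hydroxy-4-methoxy-6-prenyloxyphenyl)-3-oxoprop-1-enyl]phenyl pivalate | COc1cc(O)c(C(=O)/C=C/c2ccc(OC(=O)C(C)(C)C)cc2)c(OCC=C(C)C)c1
F3 | step 5 | (R)-4-(1-hydroxyprop-2-enyl)phenyl pivalate | O[C@@H](c1ccc(OC(=O)C(C)(C)C)cc1)C=C
F4 | step 12 | (2S,4R)-5-(tert-butyldimethylsilyloxy)-7-methoxy-8-prenyl-4'-pivaloyloxyflavan-4-ol | COc1cc(O[Si](C)(C)C(C)(C)C)c2c(c1CC=C(C)C)O[C@H](c1ccc(OC(=O)C(C)(C)C)cc1)C[C@H]2O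
F5 | step 13 | (2S,4R)-4-formyloxy-5-(tert-butyldimethylsilyloxy)-7-methoxy-8-prenyl-4'-pivaloyloxyflavan | COc1cc(O[Si](C)(C)C(C)(C)C)c2c(c1CC=C(C)C)O[C@H](c1ccc(OC(=O)C(C)(C)C)cc1)C[C@H]2OC=O
A1 | alternative 1 | (2S)-4'-O-acetyl-4-O-methyl-5-O-triisopropylsilyl derivative of the target (either C4 epimer) | COc1cc(O[Si](C(C)C)(C(C)C)C(C)C)c2c(c1CC=C(C)C)O[C@H](c1ccc(OC(C)=O)cc1)CC2OC
A2 | alternative 1 | 2-hydroxy-4-methoxy-3-(3-methylbut-2-enyl)-6-(triisopropylsilyloxy)benzaldehyde | COc1cc(O[Si](C(C)C)(C(C)C)C(C)C)c(C=O)c(O)c1CC=C(C)C
A3 | alternative 1 | 4-vinylphenyl acetate | C=Cc1ccc(OC(C)=O)cc1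
A4 | alternative 1 | 4-methoxy ortho-quinone methide derived from A2 | COC=C1C(=O)C(CC=C(C)C)=C(OC)C=C1O[Si](C(C)C)(C(C)C)C(C)C
A5 | alternative 2 | 5,7-dimethoxy-8-prenyl-4'-(tert-butyldimethylsilyloxy)flavone | COc1cc(OC)c2c(c1CC=C(C)C)OC(c1ccc(O[Si](C)(C)C(C)(C)C)cc1)=CC2=O
A6 | alternative 2 | 2-iodo-3,5-dimethoxy-6-(3-methylbut-2-enyl)phenol | COc1cc(OC)c(I)c(O)c1CC=C(C)C
A7 | alternative 2 | tert-butyl(4-ethynylphenoxy)dimethylsilane | C#Cc1ccc(O[Si](C)(C)C(C)(C)C)cc1
A8 | alternative 3 | (2S)-5,7-dimethoxy-8-prenyl-4'-pivaloyloxyflavanone | COc1cc(OC)c2c(c1CC=C(C)C)O[C@H](c1ccc(OC(=O)C(C)(C)C)cc1)CC2=O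
A9 | alternative 3 | (S)-3-[3,5-dimethoxy-2-(3-methylbut-2-enyl)phenoxy]-3-[4-(pivaloyloxy)phenyl]propanoic acid | COc1cc(OC)cc(O[C@H](c2ccc(OC(=O)C(C)(C)C)cc2)CC(=O)O)c1CC=C(C)C
A10 | alternative 3 | (S)-3-[3,5-dimethoxy-2-(3-methylbut-2-enyl)phenoxy]-3-[4-(pivaloyloxy)phenyl]propanoyl chloride | COc1cc(OC)cc(O[C@H](c2ccc(OC(=O)C(C)(C)C)cc2)CC(=O)Cl)c1CC=C(C)C
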